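The rate constants belong to no real substance.

Start with the easy question of where one molecule of coupling partner can go: it has two exits.

| setting | cedar | oak | elm | ash |
|---|---|---|---|---|
| substrate | 47 mM | 47 mM | 47 mM | 47 mM (fed, over 64.0 min) |
| coupling partner | 51.7 mM | 51.7 mM (fed, over 64.0 min) | 51.7 mM | 51.7 mM |
| remark | a single well-mixed tank run continuously and read at steady state, 80 min in it on average | a stirred flask in which coupling partner is dosed at a steady rate over 64.0 min without added volume, worked up at 80 min | a closed flask charged with all of it at once and left for 80 min | a stirred flask in which substrate is dosed at a steady rate over 64.0 min without added volume, worked up at 80 min |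
| time |  | 80 min | 80 min | 80 min |

    substrate + coupling partner ⇌ target + by-product (K1 = 2.0, k1 = 0.047 M⁻¹ s⁻¹)
    target ⇌ isomer of the product (K2 = 2.5, k2 = 1.5 × 10⁻⁴ s⁻¹)
    coupling partner ⇌ dormant form (K3 = 3.0, k3 = 8.3 × 10⁻⁴ s⁻¹)

- the set-up with the highest amount of target at the outlet or at the end, in percent of the substrate put in ("none" if the first two lie within 2 percentage points) (cedar / oak / elm / ash / none)
- amount of target at the outlet or at the end, in percent of the substrate put in, cedar
- amount of target at the outlet or at the end, in percent of the substrate put in, oak
- amount of target at the outlet or at the end, in percent of the substrate put in, elm
- amount of target at the outlet or at the end, in percent of the substrate put in, ash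

- the stated concentrations are those of everything mixed, before any reaction; amounts are the same in each set-up
- the feed brings no volume worth counting
- run time (oak): 80 min

**Two exits.** Coupling partner either meets substrate and heads for target, or slips into dormant form. Divide the forward rate of the coupling step by the forward rate of that loss. Coupling partner stands in both rates, so it cancels, and time drops out too. Call the quotient S: the coupling constant times substrate, over the constant of the loss. With the full charge of substrate present, S is 2.66, the selectivity factor at full charge. At any other moment, multiply it by the fraction of substrate present. Counting forward steps only, a share S/(1+S) of coupling partner goes the useful way, here 72.7%.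

**Oak, ash.** Apply S to the two dosed flasks. Oak holds its whole substrate at the start, so its first doses of coupling partner meet the full 2.66. Ash starts with none of its substrate in the flask. At 32.0 min it has received half of it, so S in ash at that moment is at most 1.33, lower than oak's opening value, and the forward share at that moment is at most 57.1%. Meanwhile the coupling partner in ash stands exposed: its forward half-life towards dormant form, 14 min, is shorter than the 64.0 min feed. My reckoning stops here: I expect oak above ash, but it gives no size for that gap and no yields, and it leaves cedar and elm unplaced.

**The check.** The forecast gives 30.6% for cedar, 33% for oak, 29.2% for elm and 32% for ash, best none, holding that “dosing either reagent delays target build-up and keeps a little more of it than the batch or the tank”.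

The simulation gives 30.8% for cedar, 35.2% for oak, 28.2% for elm and 29.6% for ash. Best is oak, 4.4 percentage points above cedar and 5.6 points above ash. At 40.0 min oak holds 64.9% substrate, so S reads 1.73, with 16.5 mM by-product beside 7.77 mM dormant form. Ash then holds 35.6%, so S reads 0.947, with 12.7 mM by-product beside 29.7 mM dormant form.

**Neighbour flask.** Take elm with 130 mM of coupling partner, 2.77 equiv. S contains no coupling partner, so this flask opens at the same 2.66. At 80.0 min its substrate stands at 28.2%, so S reads 0.750, against 1.32 in elm. It holds 33.7 mM by-product beside 72.0 mM dormant form, where elm holds 23.7 mM and 21.0 mM. Its target stands at 39.5%, against 28.2% in elm.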